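**Plan**

1. Retrosynthesis: the two imide N–C(=O) bonds are cut first (α-diacid plus 5,6-dihydropyridin-2(1H)-one), then the two aryl–ring bonds C1–Ar and C3–Ar are cut together (a trans cyclobutane-1,3-bis(anilide) plus two molecules of 4-iodoveratrole). Ring atoms are numbered as in the target SMILES: C1 and C3 carry the aryls, C2 and C4 the acyl groups.
2. Enabling feature: on the cyclobutane C1–C4 each aryl is cis to exactly one vicinal acyl (C1-aryl with C4-acyl, C3-aryl with C2-acyl) and the C2 and C4 acyls are trans, so a directing amide on each carbonyl can deliver one aryl to its own face.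
3. Forward: the four-membered ring is bought as trans-cyclobutane-1,3-dicarboxylic acid and no ring is formed. Order: bis(2-methylsulfanyl-anilide), twofold C–H arylation, Boc activation and peroxide cleavage to the diacid, bis(acid chloride), N-acylation of the lactam.
4. Stereochemistry: the trans C2/C4 relation comes from the purchased diacid; C1 and C3 are set by cis delivery from the C4 and C2 amides (substrate control).

Key step: step 3

Assumption: the target has an inversion centre (α-truxillic pattern) and is achiral, so the SMILES defines one diastereomer and no absolute control is needed; trans-cyclobutane-1,3-dicarboxylic acid is taken as purchased isomerically pure.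

Naming remark: compound names use IUPAC locants (carbonyl-bearing carbons 1 and 3, aryl-bearing carbons 2 and 4); the discussion uses the SMILES numbering given in the plan.

**Route**

Step 1
Reactants: 1 trans-cyclobutane-1,3-dicarboxylic acid
Product: 2 trans-cyclobutane-1,3-dicarbonyl dichloride
Conditions: (COCl)2 (2.5 equiv), DMF (cat.), CH2Cl2, 0 °C to rt; concentrate, use crude
Reagents that add atoms: oxalyl chloride, ClC(=O)C(=O)Cl
Why: Acid chloride formation under Vilsmeier (DMF) catalysis is base-free, so the trans relation of the two carboxyl-bearing carbons is not disturbed.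

Step 2
Reactants: 2 trans-cyclobutane-1,3-dicarbonyl dichloride; 3 2-(methylsulfanyl)aniline
Product: 4 trans-N1,N3-bis[2-(methylsulfanyl)phenyl]cyclobutane-1,3-dicarboxamide
Conditions: 3 (2.2 equiv), pyridine (3 equiv), CH2Cl2, 0 °C to rt; recrystallise
Reagents that add atoms: none
Why: N-Acylation of an aniline by an acid chloride with pyridine as HCl scavenger, a base too weak to form the ketene, should carry the trans configuration into the bis(anilide).

Step 3
Reactants: 4 trans-N1,N3-bis[2-(methylsulfanyl)phenyl]cyclobutane-1,3-dicarboxamide; 5 4-iodo-1,2-dimethoxybenzene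
Product: 7 (1α,2α,3β,4β)-2,4-bis(3,4-dimethoxyphenyl)-N1,N3-bis[2-(methylsulfanyl)phenyl]cyclobutane-1,3-dicarboxamide (α, centrosymmetric), via rac-(1α,2α,3β)-2-(3,4-dimethoxyphenyl)-N1,N3-bis[2-(methylsulfanyl)phenyl]cyclobutane-1,3-dicarboxamide 6 (not isolated)
Conditions: 5 (5 equiv), Pd(OAc)2 (20 mol %), Ag2CO3 (3 equiv), PivOH (2 equiv), HFIP, 90 °C, sealed tube
Reagents that add atoms: none
Why: Each deprotonated anilide binds Pd(II) as an N,S-chelate and, by carboxylate-assisted concerted metalation–deprotonation, palladates the ring methylene C–H cis to it (five-membered palladacycle); oxidative addition of 5 to Pd(IV), C–C reductive elimination with retention and iodide abstraction by silver then form first the C1–aryl bond (racemic 6) and then the C3–aryl bond. The closest known reaction type is the palladium-catalysed, bidentate-auxiliary-directed cis-β-C(sp3)–H arylation of cyclobutanecarboxamides with aryl iodides under Pd(OAc)2/Ag2CO3/PivOH in HFIP. No ring is closed; the cyclobutane is present from compound 1. Each new stereocentre (C1, C3) is set by its delivering amide (on C4 and C2 respectively), because the palladacycle can only be cis-fused to the four-membered ring, and the trans relation of the two amides therefore places the aryls on opposite faces (α pattern). The selectivity needed is that the second aryl is delivered by the C2 amide, which is trans to the first aryl, and not again by the C4 amide, which would give the cis-diaryl isomer; the weakly chelating thioether anilide in HFIP/PivOH is chosen because it is known to stop after one arylation when the amide has a cis β-aryl neighbour yet still to arylate its free methylene when the β-aryl is trans, whereas the 8-quinolyl amide is known to arylate both methylenes from a single amide. A third arylation is excluded because the remaining ring C–H bonds are tertiary, and both enantiomers of 6 converge on the achiral 7.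

Step 4
Reactants: 7 (1α,2α,3β,4β)-2,4-bis(3,4-dimethoxyphenyl)-N1,N3-bis[2-(methylsulfanyl)phenyl]cyclobutane-1,3-dicarboxamide
Product: 8 (1α,2α,3β,4β)-N1,N3-bis(tert-butoxycarbonyl)-2,4-bis(3,4-dimethoxyphenyl)-N1,N3-bis[2-(methylsulfanyl)phenyl]cyclobutane-1,3-dicarboxamide
Conditions: Boc2O (4 equiv), DMAP (0.4 equiv), MeCN, rt to 45 °C
Reagents that add atoms: di-tert-butyl dicarbonate, CC(C)(C)OC(=O)OC(=O)OC(C)(C)C
Why: DMAP-catalysed N-tert-butoxycarbonylation of secondary anilides (amide activation) twists each amide out of conjugation and turns the anilide nitrogen into a carbamate leaving group without touching a stereocentre.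

Step 5
Reactants: 8 (1α,2α,3β,4β)-N1,N3-bis(tert-butoxycarbonyl)-2,4-bis(3,4-dimethoxyphenyl)-N1,N3-bis[2-(methylsulfanyl)phenyl]cyclobutane-1,3-dicarboxamide
Product: 10 (1α,2α,3β,4β)-2,4-bis(3,4-dimethoxyphenyl)cyclobutane-1,3-dicarboxylic acid (α-diacid), via (1α,2α,3β,4β)-2,4-bis(3,4-dimethoxyphenyl)cyclobutane-1,3-dicarboperoxoic acid (as its dilithium salt) 9 (not isolated)
Conditions: LiOH·H2O (4 equiv), 30% H2O2 (10 equiv), THF/H2O 3:1, 0 °C to rt; aq. Na2SO3; 1 M HCl to pH 2
Reagents that add atoms: hydrogen peroxide, OO
Why: Lithium hydroperoxide, as in the cleavage of N-acyl oxazolidinones, should attack the acyl carbonyl of an N-acyl carbamate in preference to the carbamate carbonyl and is too weakly basic to epimerise the ring carbons; the percarboxylate is reduced to the carboxylate by sulfite on work-up.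

Step 6
Reactants: 10 (1α,2α,3β,4β)-2,4-bis(3,4-dimethoxyphenyl)cyclobutane-1,3-dicarboxylic acid
Product: 11 (1α,2α,3β,4β)-2,4-bis(3,4-dimethoxyphenyl)cyclobutane-1,3-dicarbonyl dichloride
Conditions: (COCl)2 (3 equiv), DMF (cat.), CH2Cl2, 0 °C to rt; concentrate cold, use at once
Reagents that add atoms: oxalyl chloride, ClC(=O)C(=O)Cl
Why: Vilsmeier-catalysed acid chloride formation is base-free and uses no Lewis acid, so neither epimerisation nor Friedel–Crafts attack on the veratryl rings is expected.

Step 7
Reactants: 11 (1α,2α,3β,4β)-2,4-bis(3,4-dimethoxyphenyl)cyclobutane-1,3-dicarbonyl dichloride; 12 5,6-dihydropyridin-2(1H)-one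
Product: 14 1,1'-{[(1α,2α,3β,4β)-2,4-bis(3,4-dimethoxyphenyl)cyclobutane-1,3-diyl]dicarbonyl}bis(5,6-dihydropyridin-2(1H)-one) (target CNP0199212.1), via 1-lithio-5,6-dihydropyridin-2(1H)-one 13 (not isolated)
Conditions: 12 (2.3 equiv), LiHMDS (2.2 equiv), THF, −78 °C; then 11 in THF, −78 to 0 °C; aq. NH4Cl
Reagents that add atoms: none
Why: N-Acylation of a lithium lactamate by an acid chloride (imide formation) is the standard entry to N-acyl-5,6-dihydropyridin-2-ones, and complete N-deprotonation at −78 °C before the acid chloride is added should keep free base from the acyl α-hydrogens, so the α configuration is retained.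

**Compound list**

1 | trans-cyclobutane-1,3-dicarboxylic acid | C1[C@H](C(=O)O)C[C@H]1C(=O)O | starting material
2 | trans-cyclobutane-1,3-dicarbonyl dichloride | C1[C@H](C(=O)Cl)C[C@H]1C(=O)Cl | intermediate
3 | 2-(methylsulfanyl)aniline | CSc1ccccc1N | starting material
4 | trans-N1,N3-bis[2-(methylsulfanyl)phenyl]cyclobutane-1,3-dicarboxamide | C1[C@H](C(=O)Nc2ccccc2SC)C[C@H]1C(=O)Nc1ccccc1SC | intermediate
5 | 4-iodo-1,2-dimethoxybenzene | COc1ccc(I)cc1OC | starting material
6 | rac-(1α,2α,3β)-2-(3,4-dimethoxyphenyl)-N1,N3-bis[2-(methylsulfanyl)phenyl]cyclobutane-1,3-dicarboxamide (aryl cis to one vicinal amide, trans to the other; racemic, one enantiomer drawn) | COc1ccc([C@H]2[C@H](C(=O)Nc3ccccc3SC)C[C@H]2C(=O)Nc2ccccc2SC)cc1OC | intermediate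
7 | (1α,2α,3β,4β)-2,4-bis(3,4-dimethoxyphenyl)-N1,N3-bis[2-(methylsulfanyl)phenyl]cyclobutane-1,3-dicarboxamide | COc1ccc([C@H]2[C@H](C(=O)Nc3ccccc3SC)[C@H](c3ccc(OC)c(OC)c3)[C@H]2C(=O)Nc2ccccc2SC)cc1OC | intermediate
8 | (1α,2α,3β,4β)-N1,N3-bis(tert-butoxycarbonyl)-2,4-bis(3,4-dimethoxyphenyl)-N1,N3-bis[2-(methylsulfanyl)phenyl]cyclobutane-1,3-dicarboxamide | COc1ccc([C@H]2[C@H](C(=O)N(C(=O)OC(C)(C)C)c3ccccc3SC)[C@H](c3ccc(OC)c(OC)c3)[C@H]2C(=O)N(C(=O)OC(C)(C)C)c2ccccc2SC)cc1OC | intermediate
9 | (1α,2α,3β,4β)-2,4-bis(3,4-dimethoxyphenyl)cyclobutane-1,3-dicarboperoxoic acid (dilithium salt in the flask) | COc1ccc([C@H]2[C@H](C(=O)OO)[C@H](c3ccc(OC)c(OC)c3)[C@H]2C(=O)OO)cc1OC | intermediate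
10 | (1α,2α,3β,4β)-2,4-bis(3,4-dimethoxyphenyl)cyclobutane-1,3-dicarboxylic acid | COc1ccc([C@H]2[C@H](C(=O)O)[C@H](c3ccc(OC)c(OC)c3)[C@H]2C(=O)O)cc1OC | intermediate
11 | (1α,2α,3β,4β)-2,4-bis(3,4-dimethoxyphenyl)cyclobutane-1,3-dicarbonyl dichloride | COc1ccc([C@H]2[C@H](C(=O)Cl)[C@H](c3ccc(OC)c(OC)c3)[C@H]2C(=O)Cl)cc1OC | intermediate
12 | 5,6-dihydropyridin-2(1H)-one | O=C1C=CCCN1 | starting material
13 | 1-lithio-5,6-dihydropyridin-2(1H)-one | [Li]N1CCC=CC1=O | intermediate
14 | 1,1'-{[(1α,2α,3β,4β)-2,4-bis(3,4-dimethoxyphenyl)cyclobutane-1,3-diyl]dicarbonyl}bis(5,6-dihydropyridin-2(1H)-one) | COc1ccc([C@H]2[C@H](C(=O)N3CCC=CC3=O)[C@H](c3ccc(OC)c(OC)c3)[C@H]2C(=O)N2CCC=CC2=O)cc1OC | target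

**Step count**

Total steps: 7. Longest linear sequence: 7 (1 to 14).

**Steps most likely to fail**

Step 3. The second palladation may be carried out by the amide that already delivered the first aryl (poor discrimination between the two directing amides), which would give the cis-diaryl diastereomer; the reaction may also stop at mono-arylation through binding of palladium by the bis-chelating products. The fallback gives up C–H arylation for a cycloaddition and sets out from 5. A Heck reaction of 5 with acrylic acid (Pd(OAc)2 cat., Et3N, DMF, 90 °C) should give (E)-3-(3,4-dimethoxyphenyl)prop-2-enoic acid F1. Irradiation of the crystalline acid (λ > 300 nm, stirred aqueous suspension of the powder), in which the molecules are expected to stack head-to-tail, should give the centrosymmetric head-to-tail [2+2] dimer by topochemical photodimerisation. This is diacid 10, where the route is rejoined before step 6.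

Step 7. The lithium lactamate may deprotonate the hindered acid chloride at the ring carbon (ketene formation with loss of configuration or oligomerisation), acylate on oxygen, or fail to complete the second acylation. The fallback replaces the lactam anion by a neutral silyl-transfer acylation and sets out from 12. Silylation (TMSCl, Et3N, toluene, rt) should give 1-(trimethylsilyl)-5,6-dihydropyridin-2(1H)-one F2. Heating F2 with 11 in toluene should transfer the acyl groups to nitrogen with loss of chlorotrimethylsilane under base-free conditions and arrive directly at 14.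

Step 5. The hydroperoxide may attack the carbamate carbonyl instead of the hindered ring acyl (loss of Boc and return of the anilide), and peroxide or percarboxylate may be consumed in oxidation at sulfur. The fallback replaces oxidative hydrolysis by alcoholysis and hydrogenolysis and sets out from 8. Lithium benzyloxide (BnOH, n-BuLi, THF, 0 °C) should transesterify both N-acyl carbamates to dibenzyl (1α,2α,3β,4β)-2,4-bis(3,4-dimethoxyphenyl)cyclobutane-1,3-dicarboxylate F3. After chromatographic removal of the sulfur-containing carbamate, hydrogenolysis (H2, Pd/C, EtOAc, rt) should give diacid 10, where the route is rejoined before step 6.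

**Further compounds**

F1 | step 3 | (E)-3-(3,4-dimethoxyphenyl)prop-2-enoic acid | COc1ccc(/C=C/C(=O)O)cc1OC
F2 | step 7 | 1-(trimethylsilyl)-5,6-dihydropyridin-2(1H)-one | C[Si](C)(C)N1CCC=CC1=O
F3 | step 5 | dibenzyl (1α,2α,3β,4β)-2,4-bis(3,4-dimethoxyphenyl)cyclobutane-1,3-dicarboxylate | COc1ccc([C@H]2[C@H](C(=O)OCc3ccccc3)[C@H](c3ccc(OC)c(OC)c3)[C@H]2C(=O)OCc2ccccc2)cc1OC
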